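**Plan**
- Numbering used throughout: C1 (quaternary, CH3)–C2 (O)–C3–C4 (OH, iPr)–C5 in the five-membered ring; C5–C6 (O)–C7–C8 (CH3)=C9–C10–C1 in the seven-membered ring. The C8=C9 alkene is cis inside the ring and C7 is a CH2 between the C6 carbinol and C8, so a C6=C7 enol ether on C5 and a (Z)-C8 vinyl iodide on C1 can be joined at C7–C8.
- Retrosynthetic cuts, in order: the O2 angelate and O6 trimethoxybenzoate; C7–C8 (opens the seven-membered ring); C6=C7 (ester methylenation); C8=C9 (Z-selective olefination); C1–C10 (O2-tethered radical cyclisation); C5–C6 (carbonylation); C4–iPr; C1–CH3.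
- Forward: the fully substituted cyclopentane is built from (S)-4-silyloxycyclopentenone (steps 1–13), the seven-membered ring closes in step 14, and the two esters go on last (steps 15–18).
- Stereochemistry: C2 comes from the starting enone; C4 from organocerium addition anti to the C2 silyloxy group; C1 from the 5-exo radical cyclisation delivered from O2; C5 from hydrogen-atom transfer anti to the C4 silyloxy group; C6 from hydroboration under C5 control; the ring alkene from the Z vinyl iodide.

Key step: step 14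

Remark: α is the face of the C2 oxygen and β the face of the C1 methyl. Compounds 10–13 are mixtures of epimers at the acetal carbon, which is left undefined in their SMILES and is removed in step 11.

Step 1
Reactants: 1 (S)-4-(tert-butyldimethylsilyloxy)cyclopent-2-en-1-one
Product: 2 (3S,4S)-4-(tert-butyldimethylsilyloxy)-3-methyl-1-(trimethylsilyloxy)cyclopent-1-ene
Conditions: MeLi, CuI, Et2O, 0 °C; then 1, TMSCl, Et3N, THF, −78 °C
Reagents that add atoms: methyllithium (delivered as lithium dimethylcuprate), [Li]C; chlorotrimethylsilane, C[Si](C)(C)Cl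
Why: Cuprate conjugate addition places the methyl group on the β-carbon (future C1) anti to the silyloxy group and the enolate is trapped regiospecifically as the silyl enol ether; the new centre becomes sp2 again in step 2.

Step 2
Reactants: 2 silyl enol ether
Product: 3 (S)-4-(tert-butyldimethylsilyloxy)-3-methylcyclopent-2-en-1-one
Conditions: Pd(OAc)2 (10 mol %), O2 (1 atm), DMSO, rt
Reagents that add atoms: none
Why: Saegusa–Ito oxidation by divalent palladium restores the enone exactly at the position of the enol ether, now with the β-methyl group in place.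

Step 3
Reactants: 3 β-methyl enone
Product: 4 (S)-4-(tert-butyldimethylsilyloxy)-2-iodo-3-methylcyclopent-2-en-1-one
Conditions: I2, pyridine, DMAP (cat.), CH2Cl2, rt
Reagents that add atoms: iodine, [I][I]
Why: Amine-mediated α-iodination of an enone (conjugate addition of the amine, iodination of the enolate, elimination) puts iodine on the α-carbon (future C5).

Step 4
Reactants: 4 α-iodo enone
Product: 5 (1S,4S)-4-(tert-butyldimethylsilyloxy)-2-iodo-3-methyl-1-(propan-2-yl)cyclopent-2-en-1-ol
Conditions: iPrMgCl, CeCl3, THF, −78 °C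
Reagents that add atoms: isopropylmagnesium chloride, CC(C)[Mg]Cl
Why: 1,2-Addition of the weakly basic organocerium reagent occurs on the ketone face opposite the silyloxy group, which sets C4 with its hydroxyl cis to O2 and avoids enolisation or reduction.

Step 5
Reactants: 5 iodo alcohol; 6 4-methoxybenzyl alcohol
Product: 7 4-methoxybenzyl 3-(tert-butyldimethylsilyloxy)-5-hydroxy-2-methyl-5-(propan-2-yl)cyclopent-1-ene-1-carboxylate (3-O and 5-OH cis)
Conditions: Pd(PPh3)2Cl2 (5 mol %), CO (1 atm), 6, Et3N, DMF, 70 °C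
Reagents that add atoms: carbon monoxide, [C-]#[O+]; 4-methoxybenzyl alcohol (6), COc1ccc(CO)cc1
Why: Palladium-catalysed alkoxycarbonylation (oxidative addition of the vinyl iodide to zerovalent palladium, CO insertion, capture of the acyl palladium by 6) installs C6 as the ester that is later methylenated.

Step 6
Reactants: 7 silyl ether
Product: 8 4-methoxybenzyl 3,5-dihydroxy-2-methyl-5-(propan-2-yl)cyclopent-1-ene-1-carboxylate (cis-diol)
Conditions: Bu4NF, THF, 0 °C
Reagents that add atoms: none
Why: Fluoride desilylation frees O2 so that it can carry the radical tether.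

Step 7
Reactants: 8 diol; 9 ethyl vinyl ether
Product: 10 O2-(2-bromo-1-ethoxyethyl) mixed acetal of 8
Conditions: NBS, 9, CH2Cl2, −40 → 0 °C
Reagents that add atoms: ethyl vinyl ether (9), C=COCC; N-bromosuccinimide, O=C1CCC(=O)N1Br
Why: Bromoetherification of the vinyl ether with capture of the oxocarbenium ion by the secondary allylic hydroxyl gives the Ueno–Stork bromoacetal; the hindered tertiary hydroxyl should not compete.

Step 8
Reactants: 10 bromoacetal
Product: 11 O4-triethylsilyl ether of 10
Conditions: Et3SiOTf, 2,6-lutidine, CH2Cl2, −78 °C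
Reagents that add atoms: triethylsilyl trifluoromethanesulfonate, CC[Si](CC)(CC)OS(=O)(=O)C(F)(F)F
Why: Silyl triflate silylation of the tertiary alcohol at low temperature should be faster than any activation of the bromine-deactivated acetal; it protects O4 and puts a bulky group on the α face next to C5.

Step 9
Reactants: 11 bromoacetal silyl ether
Product: 12 cis-fused bicyclic acetal (O2–CH(OEt)–C10H2–C1 ring; C1 β-methyl; C4 α-triethylsilyloxy, β-isopropyl; C5 α-CO2CH2C6H4OMe)
Conditions: Bu3SnH (slow addition), AIBN, benzene, 80 °C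
Reagents that add atoms: none
Why: In this Ueno–Stork radical cyclisation the primary radical adds 5-exo-trig to the enoate β-carbon C1 from the face of the O2 tether, which makes C1 quaternary with the two-carbon arm cis to O2, and the C5 ester radical should then take hydrogen from Bu3SnH on the β face, away from the C4 silyloxy group, leaving the ester α.

Step 10
Reactants: 12 bicyclic ethyl acetal
Product: 13 lactol corresponding to 12
Conditions: AcOH/THF/H2O (3:1:1), 35 °C
Reagents that add atoms: water, O
Why: Acid-catalysed acetal hydrolysis of the 2-ethoxytetrahydrofuran should be much faster than cleavage of the hindered tertiary silyl ether or of the 4-methoxybenzyl ester.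

Step 11
Reactants: 13 lactol; 14 ethyltriphenylphosphonium iodide
Product: 19 C1 α-[(Z)-3-iodobut-2-enyl] C2 α-alcohol (C4 α-OSiEt3; C5 α-ester), via ethylidenetriphenylphosphorane 15 (not isolated), via 1-iodoethylphosphonium iodide 16 (not isolated), via iodo ylide 17 (not isolated), via hydroxy aldehyde 18 (not isolated)
Conditions: 14, n-BuLi, THF, rt; I2, −78 °C; NaN(SiMe3)2, −20 °C; then 13, −78 → −10 °C
Reagents that add atoms: ethyltriphenylphosphonium iodide (14), CC[P+](c1ccccc1)(c1ccccc1)c1ccccc1.[I-]; iodine, [I][I]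
Why: In this Stork–Zhao olefination the base opens the lactol to hydroxy aldehyde 18, and the kinetically controlled Wittig reaction of the α-iodo ylide gives the Z-2-iodoalkene (iodine cis to the chain), which fixes the geometry of the future ring alkene.

Step 12
Reactants: 19 vinyl iodide alcohol
Product: 20 O2-tert-butyldimethylsilyl ether of 19
Conditions: t-BuMe2SiOTf, 2,6-lutidine, CH2Cl2, −78 → 0 °C
Reagents that add atoms: tert-butyldimethylsilyl trifluoromethanesulfonate, CC(C)(C)[Si](C)(C)OS(=O)(=O)C(F)(F)F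
Why: Silyl triflate silylation of the hindered secondary alcohol protects O2 for the titanium and borane steps and keeps O2 and O4 distinguishable.

Step 13
Reactants: 20 ester
Product: 21 C5 α-[1-(4-methoxybenzyloxy)vinyl] cyclopentane (C1 α-(Z)-3-iodobut-2-enyl; C2 α-OSiMe2t-Bu; C4 α-OSiEt3)
Conditions: Cp2TiMe2, toluene, 75 °C, dark
Reagents that add atoms: dimethyltitanocene, C[Ti+2]C.c1cc[cH-]c1.c1cc[cH-]c1
Why: In the Petasis methylenation, titanocene methylidene formed on heating converts the ester carbonyl through an oxatitanacyclobutane into the C6=C7 enol ether; the vinyl iodide and silyl ethers should be inert.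

Step 14
Reactants: 21 enol ether vinyl iodide
Product: 23 cis-fused hydroazulene (2α-OSiMe2t-Bu; 4α-OSiEt3; (6R)-6-(4-methoxybenzyloxy), O6 anti to O4; C8=C9), via alkylborane 22 (not isolated)
Conditions: 9-BBN dimer, THF, rt; then slow addition to Pd(dppf)Cl2 (10 mol %), AsPh3, Cs2CO3 (aq.), DMF/THF, 50 °C, high dilution
Reagents that add atoms: none
Why: 9-BBN adds syn across the electron-rich 1,1-disubstituted enol ether with boron on terminal C7 and hydrogen on C6, and then oxidative addition of the C8–I bond to zerovalent palladium, base-assisted transmetallation of the primary alkylborane and reductive elimination form C7–C8. The closest known reaction type is the B-alkyl Suzuki–Miyaura coupling of alkyl-9-BBN reagents made from enol ethers, together with intramolecular B-alkyl Suzuki ring closures and couplings of (Z)-2-iodo-2-alkenes. The seven-membered ring closes through an eight-membered palladacycle with the new alkene endocyclic, which the cis arms on C1 and C5 favour. The new C6 centre is controlled by C5: with C5–H eclipsing the C6=C7 bond (allylic strain) the borane should approach from the C1 side, anti to the C4 carbon carrying the triethylsilyloxy group, which places O6 anti to O4. The step needs hydroboration of the enol ether in preference to the vinyl iodide, boron on C7, retention of the Z geometry and cyclisation in preference to oligomerisation; these are secured by the electronic and steric difference between the two alkenes, the polarisation of the enol ether, the stereospecific palladium steps and high dilution.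

Step 15
Reactants: 23 4-methoxybenzyl ether
Product: 24 (6R)-C6 alcohol (2α-OSiMe2t-Bu; 4α-OSiEt3)
Conditions: DDQ, CH2Cl2/pH 7 buffer, 0 °C
Reagents that add atoms: none
Why: Oxidative cleavage of the 4-methoxybenzyl ether by DDQ (hydride abstraction, hydrolysis of the oxocarbenium ion) frees O6 and should leave the silyl ethers and the trisubstituted alkene untouched under buffered conditions.

Step 16
Reactants: 24 C6 alcohol; 25 3,4,5-trimethoxybenzoyl chloride
Product: 26 C6 3,4,5-trimethoxybenzoate (2α-OSiMe2t-Bu; 4α-OSiEt3)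
Conditions: 25, Et3N, DMAP, CH2Cl2, rt
Reagents that add atoms: 3,4,5-trimethoxybenzoyl chloride (25), COc1cc(C(=O)Cl)cc(OC)c1OC
Why: DMAP-catalysed acylation of the only free hydroxyl gives the C6 ester with retention at C6.

Step 17
Reactants: 26 bis-silyl ether
Product: 27 2α,4α-diol C6 3,4,5-trimethoxybenzoate
Conditions: HF·pyridine, pyridine, THF, 0 °C → rt
Reagents that add atoms: none
Why: Fluoride-mediated desilylation removes both silyl ethers, and the benzoate and the tertiary alcohol should tolerate buffered HF.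

Step 18
Reactants: 27 diol; 28 angelic acid
Product: 30 target, (1R,2S,4S,5R,6R) in the numbering used here, via mixed anhydride 29 (not isolated)
Conditions: 28, 2,4,6-trichlorobenzoyl chloride, Et3N, toluene, rt; then 27, 80 °C
Reagents that add atoms: angelic acid (28), C/C=C(/C)C(=O)O
Why: Yamaguchi-type esterification through the mixed anhydride, run without DMAP so that the Z double bond does not isomerise to the tiglate, acylates the secondary O2 only, since the tertiary C4 hydroxyl is too hindered.

**Compound list**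
1 | (S)-4-(tert-butyldimethylsilyloxy)cyclopent-2-en-1-one | CC(C)(C)[Si](C)(C)O[C@H]1CC(=O)C=C1 | starting material
2 | (3S,4S)-4-(tert-butyldimethylsilyloxy)-3-methyl-1-(trimethylsilyloxy)cyclopent-1-ene (methyl trans to the silyloxy group) | CC(C)(C)[Si](C)(C)O[C@H]1CC(O[Si](C)(C)C)=C[C@@H]1C | intermediate
3 | (S)-4-(tert-butyldimethylsilyloxy)-3-methylcyclopent-2-en-1-one | CC(C)(C)[Si](C)(C)O[C@H]1CC(=O)C=C1C | intermediate
4 | (S)-4-(tert-butyldimethylsilyloxy)-2-iodo-3-methylcyclopent-2-en-1-one | CC(C)(C)[Si](C)(C)O[C@H]1CC(=O)C(I)=C1C | intermediate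
5 | (1S,4S)-4-(tert-butyldimethylsilyloxy)-2-iodo-3-methyl-1-(propan-2-yl)cyclopent-2-en-1-ol (hydroxyl cis to the silyloxy group) | CC(C)(C)[Si](C)(C)O[C@H]1C[C@](O)(C(C)C)C(I)=C1C | intermediate
6 | 4-methoxybenzyl alcohol | COc1ccc(CO)cc1 | starting material
7 | 4-methoxybenzyl 3-(tert-butyldimethylsilyloxy)-5-hydroxy-2-methyl-5-(propan-2-yl)cyclopent-1-ene-1-carboxylate (3-O and 5-OH cis) | CC(C)(C)[Si](C)(C)O[C@H]1C[C@](O)(C(C)C)C(C(=O)OCc2ccc(OC)cc2)=C1C | intermediate
8 | 4-methoxybenzyl 3,5-dihydroxy-2-methyl-5-(propan-2-yl)cyclopent-1-ene-1-carboxylate (cis-diol) | O[C@H]1C[C@](O)(C(C)C)C(C(=O)OCc2ccc(OC)cc2)=C1C | intermediate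
9 | ethyl vinyl ether | C=COCC | starting material
10 | O2-(2-bromo-1-ethoxyethyl) mixed acetal of 8 | BrCC(OCC)O[C@H]1C[C@](O)(C(C)C)C(C(=O)OCc2ccc(OC)cc2)=C1C | intermediate
11 | O4-triethylsilyl ether of 10 | BrCC(OCC)O[C@H]1C[C@](O[Si](CC)(CC)CC)(C(C)C)C(C(=O)OCc2ccc(OC)cc2)=C1C | intermediate
12 | cis-fused bicyclic ethyl acetal (C1 β-methyl, α-CH2 of the acetal ring; C4 α-OSiEt3; C5 α-ester) | O1[C@H]2C[C@](O[Si](CC)(CC)CC)(C(C)C)[C@@H](C(=O)OCc3ccc(OC)cc3)[C@@]2(C)CC1OCC | intermediate
13 | lactol corresponding to 12 | O1[C@H]2C[C@](O[Si](CC)(CC)CC)(C(C)C)[C@@H](C(=O)OCc3ccc(OC)cc3)[C@@]2(C)CC1O | intermediate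
14 | ethyltriphenylphosphonium iodide | CC[P+](c1ccccc1)(c1ccccc1)c1ccccc1.[I-] | starting material
15 | ethylidenetriphenylphosphorane | CC=P(c1ccccc1)(c1ccccc1)c1ccccc1 | intermediate (not isolated)
16 | (1-iodoethyl)triphenylphosphonium iodide | CC(I)[P+](c1ccccc1)(c1ccccc1)c1ccccc1.[I-] | intermediate (not isolated)
17 | (1-iodoethylidene)triphenylphosphorane | CC(I)=P(c1ccccc1)(c1ccccc1)c1ccccc1 | intermediate (not isolated)
18 | open-chain hydroxy aldehyde (C1 α-CH2CHO; C2 α-OH; C4 α-OSiEt3; C5 α-ester) | O[C@H]1C[C@](O[Si](CC)(CC)CC)(C(C)C)[C@@H](C(=O)OCc2ccc(OC)cc2)[C@@]1(C)CC=O | intermediate (not isolated)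
19 | C1 α-[(Z)-3-iodobut-2-enyl] C2 α-alcohol (C4 α-OSiEt3; C5 α-ester) | O[C@H]1C[C@](O[Si](CC)(CC)CC)(C(C)C)[C@@H](C(=O)OCc2ccc(OC)cc2)[C@@]1(C)C/C=C(/C)I | intermediate
20 | O2-tert-butyldimethylsilyl ether of 19 | CC(C)(C)[Si](C)(C)O[C@H]1C[C@](O[Si](CC)(CC)CC)(C(C)C)[C@@H](C(=O)OCc2ccc(OC)cc2)[C@@]1(C)C/C=C(/C)I | intermediate
21 | C5 α-[1-(4-methoxybenzyloxy)vinyl] cyclopentane with C1 α-(Z)-3-iodobut-2-enyl arm | CC(C)(C)[Si](C)(C)O[C@H]1C[C@](O[Si](CC)(CC)CC)(C(C)C)[C@@H](C(=C)OCc2ccc(OC)cc2)[C@@]1(C)C/C=C(/C)I | intermediate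
22 | C7 B-alkyl-9-borabicyclo[3.3.1]nonane from 21 | CC(C)(C)[Si](C)(C)O[C@H]1C[C@](O[Si](CC)(CC)CC)(C(C)C)[C@@H]([C@@H](CB2C3CCCC2CCC3)OCc2ccc(OC)cc2)[C@@]1(C)C/C=C(/C)I | intermediate (not isolated)
23 | cis-fused hydroazulene, (6R)-6-(4-methoxybenzyloxy), 2α-OSiMe2t-Bu, 4α-OSiEt3, C8=C9 | CC(C)(C)[Si](C)(C)O[C@H]1C[C@](O[Si](CC)(CC)CC)(C(C)C)[C@H]2[C@H](OCc3ccc(OC)cc3)CC(C)=CC[C@@]12C | intermediate
24 | (6R)-C6 alcohol | CC(C)(C)[Si](C)(C)O[C@H]1C[C@](O[Si](CC)(CC)CC)(C(C)C)[C@H]2[C@H](O)CC(C)=CC[C@@]12C | intermediate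
25 | 3,4,5-trimethoxybenzoyl chloride | COc1cc(C(=O)Cl)cc(OC)c1OC | starting material
26 | C6 3,4,5-trimethoxybenzoate, bis-silyl ether | CC(C)(C)[Si](C)(C)O[C@H]1C[C@](O[Si](CC)(CC)CC)(C(C)C)[C@H]2[C@H](OC(=O)c3cc(OC)c(OC)c(OC)c3)CC(C)=CC[C@@]12C | intermediate
27 | 2α,4α-diol C6 3,4,5-trimethoxybenzoate | O[C@H]1C[C@](O)(C(C)C)[C@H]2[C@H](OC(=O)c3cc(OC)c(OC)c(OC)c3)CC(C)=CC[C@@]12C | intermediate
28 | angelic acid, (Z)-2-methylbut-2-enoic acid | C/C=C(/C)C(=O)O | starting material
29 | angelic 2,4,6-trichlorobenzoic mixed anhydride | C/C=C(/C)C(=O)OC(=O)c1c(Cl)cc(Cl)cc1Cl | intermediate (not isolated)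
30 | CNP0112256.1, 2-O-angeloyl 6-O-(3,4,5-trimethoxybenzoyl) hydroazulene triol derivative | C/C=C(/C)C(=O)O[C@H]1C[C@](O)(C(C)C)[C@H]2[C@H](OC(=O)c3cc(OC)c(OC)c(OC)c3)CC(C)=CC[C@@]12C | target

**Step count**
Total steps: 18. Longest linear sequence: 18 steps (1 → 30).

**Steps most likely to fail**

Step 14. The borane may be delivered to the other face of the enol ether (poor or reversed facial selectivity at C6) while the ring still closes. The fallback sets out from 23, obtained together with or replaced by its C6 epimer, the 6-epi ether F1, and comes back at 27. DDQ removes the benzyl group from both epimers to give 24 and the 6-epi alcohol F2. Dess–Martin periodinane oxidises both to the single C6 ketone F3. Buffered HF·pyridine at 0 °C removes only the tertiary triethylsilyl group to give the β-hydroxy ketone F4. Me4NBH(OAc)3 in MeCN/AcOH at −20 °C (Evans–Saksena reduction) then delivers hydride from the boron bound to O4 onto the α face of the ketone and should give the 4,6-anti diol F5. Acylation of its secondary hydroxyl with 25 gives the silyl ether ester F6, and HF·pyridine at room temperature gives 27. C6 is then set by directed reduction and no longer by the hydroboration.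

Step 9. Hydrogen-atom transfer may occur on the α face of the C5 radical and leave the ester on the β face. The fallback sets out from 11 and comes back at 12. The cyclisation then gives the 5-epi ester F7, which is equilibrated with a catalytic amount of NaH in 4-methoxybenzyl alcohol/THF at room temperature; the alkoxide matches the ester, so exchange is degenerate. Reversible enolisation should move the ester to the α face, trans to the isopropyl group, which is expected to be the more stable arrangement. C5 is then set under thermodynamic control in place of kinetic hydrogen transfer.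

Step 11. The lactolate may not open to the aldehyde below the temperature at which the α-iodo ylide decomposes, so the olefination stalls. The fallback sets out from 13 and comes back at 20. Wittig methylenation of the lactol (methyltriphenylphosphonium bromide, KOt-Bu, THF, rt) gives the allyl alcohol F8. t-BuMe2SiOTf/2,6-lutidine gives the allyl silyl ether F9. OsO4 (cat.)/NaIO4 with 2,6-lutidine in dioxane/H2O cleaves the terminal alkene to the silyloxy aldehyde F10, which cannot close to a lactol. The Stork–Zhao olefination under the conditions of step 11 at −78 °C then gives 20 directly.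

Further compounds
F1 | step 14 | 6-epi ether, (6S)-epimer of 23 | CC(C)(C)[Si](C)(C)O[C@H]1C[C@](O[Si](CC)(CC)CC)(C(C)C)[C@H]2[C@@H](OCc3ccc(OC)cc3)CC(C)=CC[C@@]12C
F2 | step 14 | 6-epi alcohol, (6S)-epimer of 24 | CC(C)(C)[Si](C)(C)O[C@H]1C[C@](O[Si](CC)(CC)CC)(C(C)C)[C@H]2[C@@H](O)CC(C)=CC[C@@]12C
F3 | step 14 | C6 ketone (2α-OSiMe2t-Bu; 4α-OSiEt3) | CC(C)(C)[Si](C)(C)O[C@H]1C[C@](O[Si](CC)(CC)CC)(C(C)C)[C@H]2C(=O)CC(C)=CC[C@@]12C
F4 | step 14 | β-hydroxy ketone (4α-OH; 2α-OSiMe2t-Bu) | CC(C)(C)[Si](C)(C)O[C@H]1C[C@](O)(C(C)C)[C@H]2C(=O)CC(C)=CC[C@@]12C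
F5 | step 14 | 4,6-anti diol (2α-OSiMe2t-Bu) | CC(C)(C)[Si](C)(C)O[C@H]1C[C@](O)(C(C)C)[C@H]2[C@H](O)CC(C)=CC[C@@]12C
F6 | step 14 | silyl ether ester, C6 3,4,5-trimethoxybenzoate with 4α-OH and 2α-OSiMe2t-Bu | CC(C)(C)[Si](C)(C)O[C@H]1C[C@](O)(C(C)C)[C@H]2[C@H](OC(=O)c3cc(OC)c(OC)c(OC)c3)CC(C)=CC[C@@]12C
F7 | step 9 | 5-epi ester, C5 epimer of 12 (ester β) | O1[C@H]2C[C@](O[Si](CC)(CC)CC)(C(C)C)[C@H](C(=O)OCc3ccc(OC)cc3)[C@@]2(C)CC1OCC
F8 | step 11 | allyl alcohol (C1 α-allyl; C2 α-OH) | O[C@H]1C[C@](O[Si](CC)(CC)CC)(C(C)C)[C@@H](C(=O)OCc2ccc(OC)cc2)[C@@]1(C)CC=C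
F9 | step 11 | allyl silyl ether (C2 α-OSiMe2t-Bu) | CC(C)(C)[Si](C)(C)O[C@H]1C[C@](O[Si](CC)(CC)CC)(C(C)C)[C@@H](C(=O)OCc2ccc(OC)cc2)[C@@]1(C)CC=C
F10 | step 11 | silyloxy aldehyde (C1 α-CH2CHO; C2 α-OSiMe2t-Bu) | CC(C)(C)[Si](C)(C)O[C@H]1C[C@](O[Si](CC)(CC)CC)(C(C)C)[C@@H](C(=O)OCc2ccc(OC)cc2)[C@@]1(C)CC=O
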